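Rings A (the thiophene bearing CH2O) and B (the thiophene bearing the alkyne) are both opened at their C–S bonds. Their eight ring carbons, C2–C5 of ring A and C2'–C5' of ring B, continue the CH2O carbon as one unbranched C9 chain in which each sulfur bridges the ends of a four-carbon unit, the pattern of a conjugated tetrayne. In one pot, two sulfide ions convert the linear precursor HOCH2–(C≡C)4–SiMe3 into [2,2'-bithiophen]-5-ylmethanol, forming four C–S bonds and both rings. The tetrayne comes from two butadiyne units and formaldehyde; an esterification, an α-iodination and a Sonogashira coupling with a preformed butynyl ester complete the target.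

Key step: step 5

Remarks on the chemistry:
- The target has no stereocentre and no configured double bond, because the senecioate alkene carries two methyl groups on one carbon.
- Chain numbering used below: C1 is the CH2OH carbon, C2–C5 become ring A and C6–C9 become ring B.
- The precursor keeps its hydroxyl free, so no protecting-group steps are needed. It keeps a trimethylsilyl cap because the sulfide medium removes that cap itself, so the terminal tetrayne exists only briefly and only in the presence of excess sulfide.
- One batch of silyl diyne 3 from step 1 is divided: one part is hydroxymethylated in step 2, the other is the terminal-alkyne partner in step 4.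
- Polyynes 3, 7 and 8 are assumed to be handled only as cold, dilute solutions and never taken to dryness.

Step 1
Reactants: 1 1,4-bis(trimethylsilyl)buta-1,3-diyne
Product: 3 buta-1,3-diyn-1-yl(trimethyl)silane, via lithium 4-(trimethylsilyl)buta-1,3-diyn-1-ide 2 (not isolated)
Conditions: MeLi·LiBr (1.05 equiv), Et2O, rt; aq. NH4Cl, −78 → 0 °C; kept as a dried Et2O solution
Reagents that add atoms: none
Why: MeLi·LiBr cleaves one C–Si bond selectively by nucleophilic attack at silicon, since the lithium diynide formed resists a second cleavage, and protonation of the diynide gives the volatile mono-silyl diyne, which is carried on in solution.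

Step 2
Reactants: 3 buta-1,3-diyn-1-yl(trimethyl)silane; 4 formaldehyde (as paraformaldehyde)
Product: 6 5-(trimethylsilyl)penta-2,4-diyn-1-ol, via bromomagnesium 4-(trimethylsilyl)buta-1,3-diyn-1-ide 5 (not isolated)
Conditions: EtMgBr (1.05 equiv), THF/Et2O, 0 °C → rt; then dry (CH2O)n (3 equiv), 0 °C → rt; aq. NH4Cl
Reagents that add atoms: formaldehyde (compound 4, as paraformaldehyde), C=O
Why: Ethylmagnesium bromide deprotonates the acidic diyne C–H without touching the C–Si bond, and the alkynyl Grignard reagent then undergoes the standard 1,2-addition of a metal acetylide to formaldehyde (hydroxymethylation).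

Step 3
Reactants: 6 5-(trimethylsilyl)penta-2,4-diyn-1-ol
Product: 7 5-bromopenta-2,4-diyn-1-ol
Conditions: NBS (1.1 equiv), AgNO3 (0.2 equiv), acetone, rt, dark; aq. work-up, kept as an Et2O solution
Reagents that add atoms: N-bromosuccinimide, O=C1CCC(=O)N1Br
Why: AgNO3-catalysed bromodesilylation, in which monovalent silver takes the alkynyl group from silicon and NBS brominates the silver acetylide, is a standard one-pot conversion of alkynylsilanes into 1-bromoalkynes and leaves the primary alcohol untouched.

Step 4
Reactants: 7 5-bromopenta-2,4-diyn-1-ol; 3 buta-1,3-diyn-1-yl(trimethyl)silane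
Product: 8 9-(trimethylsilyl)nona-2,4,6,8-tetrayn-1-ol
Conditions: CuCl (10 mol%), NH2OH·HCl, 30% aq. n-BuNH2, Et2O, 0 °C, slow addition of 7 to 3 (1.5 equiv); quick aq. NH4Cl work-up, product kept in solution
Reagents that add atoms: none
Why: In this Cadiot–Chodkiewicz coupling the copper acetylide of 3 attacks bromoalkyne 7 to form the C5–C6 bond, NH2OH·HCl keeps copper monovalent so that Glaser homocoupling is suppressed, and the cold two-phase medium should limit loss of the silyl cap.

Step 5
Reactants: 8 9-(trimethylsilyl)nona-2,4,6,8-tetrayn-1-ol; 9 sodium sulfide (as the nonahydrate)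
Product: 12 [2,2'-bithiophen]-5-ylmethanol, via nona-2,4,6,8-tetrayn-1-ol 10 (not isolated), via 5-(thiophen-2-yl)penta-2,4-diyn-1-ol 11 (not isolated)
Conditions: Na2S·9H2O (6 equiv), degassed DMSO, slow addition of 8 as a dilute THF solution, 20 °C then 45 °C; aq. NH4Cl
Reagents that add atoms: sodium sulfide (compound 9), [Na+].[Na+].[S-2]
Why: Hydroxide and hydrosulfide in the hydrated sulfide first cleave the C9–Si bond to give 10, after which HS− adds in anti fashion at the unhindered terminal carbon C9 and protonation of the delocalised carbanion gives a Z-enethiolate. Its sulfur attacks C6, the far carbon of the neighbouring triple bond, in a 5-endo-dig closure that forms ring B and leaves thienyl diynol 11; a second HS− then adds at either end of the C2–C5 diyne and a second 5-endo-dig closure forms ring A. The closest known reaction type is the Na2S annulation of conjugated 1,3-diynes to 2,5-disubstituted thiophenes, which is also known to repeat along longer polyynes to give oligothiophenes. No stereocentre is created, and the cis relation of sulfur and alkynyl group that each closure requires follows from the anti addition. The selectivity needed is positional: sulfide must enter at C2, C5, C6 or C9 and not at C4 or C7, which would close a thiophene across C4–C7 with an alkyne on either side; attack at the free C9–H end is least hindered and gives the carbanion delocalised over the whole chain, and entry at the hydroxymethyl end would only reverse the order in which the rings close. KOH is left out and the temperature kept low so that the propargylic CH2OH meets no stronger base than the sulfide itself.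

Step 6
Reactants: 12 [2,2'-bithiophen]-5-ylmethanol; 13 3-methylbut-2-enoic acid (senecioic acid)
Product: 14 [2,2'-bithiophen]-5-ylmethyl 3-methylbut-2-enoate
Conditions: DCC (1.2 equiv), DMAP (0.1 equiv), CH2Cl2, 0 °C → rt
Reagents that add atoms: 3-methylbut-2-enoic acid (compound 13), CC(C)=CC(=O)O
Why: In this Steglich esterification DCC activates the acid and catalytic DMAP passes the acyl group to the primary alcohol, and using the free acid at 0 °C avoids the vinylketene pathway by which an acid chloride and amine base can shift the double bond out of conjugation.

Step 7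
Reactants: 14 [2,2'-bithiophen]-5-ylmethyl 3-methylbut-2-enoate
Product: 15 (5'-iodo-[2,2'-bithiophen]-5-yl)methyl 3-methylbut-2-enoate
Conditions: NIS (1.05 equiv), DMF, 0 °C → rt, dark
Reagents that add atoms: N-iodosuccinimide, O=C1CCC(=O)N1I
Why: In this electrophilic aromatic iodination C5' is the only unsubstituted α-position of the bithiophene and is far more reactive than any β-position, while acid-free NIS should leave the thienylmethyl ester and the electron-poor alkene alone.

Step 8
Reactants: 16 but-3-yn-1-ol; 17 3-methylbutanoic anhydride
Product: 18 but-3-yn-1-yl 3-methylbutanoate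
Conditions: Et3N, DMAP (5 mol%), CH2Cl2, 0 °C → rt
Reagents that add atoms: 3-methylbutanoic anhydride (compound 17), CC(C)CC(=O)OC(=O)CC(C)C
Why: This is a DMAP-catalysed acylation of a primary alcohol by an anhydride, to which the terminal alkyne is inert.

Step 9
Reactants: 15 (5'-iodo-[2,2'-bithiophen]-5-yl)methyl 3-methylbut-2-enoate; 18 but-3-yn-1-yl 3-methylbutanoate
Product: 19 {5'-[4-(3-methylbutanoyloxy)but-1-yn-1-yl]-[2,2'-bithiophen]-5-yl}methyl 3-methylbut-2-enoate (target)
Conditions: PdCl2(PPh3)2 (3 mol%), CuI (5 mol%), Et3N, THF, rt, degassed; 18 (1.3 equiv)
Reagents that add atoms: none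
Why: In this Sonogashira coupling zerovalent palladium formed in the flask inserts into the C5'–I bond at room temperature and the copper acetylide of 18 delivers the alkynyl group, under conditions that both esters tolerate.

Compound list
1 | 1,4-bis(trimethylsilyl)buta-1,3-diyne | C[Si](C)(C)C#CC#C[Si](C)(C)C | starting material
2 | lithium 4-(trimethylsilyl)buta-1,3-diyn-1-ide | [Li]C#CC#C[Si](C)(C)C | intermediate
3 | buta-1,3-diyn-1-yl(trimethyl)silane | C#CC#C[Si](C)(C)C | intermediate
4 | formaldehyde (used as paraformaldehyde) | C=O | starting material
5 | bromomagnesium 4-(trimethylsilyl)buta-1,3-diyn-1-ide | Br[Mg]C#CC#C[Si](C)(C)C | intermediate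
6 | 5-(trimethylsilyl)penta-2,4-diyn-1-ol | OCC#CC#C[Si](C)(C)C | intermediate
7 | 5-bromopenta-2,4-diyn-1-ol | OCC#CC#CBr | intermediate
8 | 9-(trimethylsilyl)nona-2,4,6,8-tetrayn-1-ol | OCC#CC#CC#CC#C[Si](C)(C)C | intermediate
9 | sodium sulfide (used as the nonahydrate) | [Na+].[Na+].[S-2] | starting material
10 | nona-2,4,6,8-tetrayn-1-ol | OCC#CC#CC#CC#C | intermediate
11 | 5-(thiophen-2-yl)penta-2,4-diyn-1-ol | OCC#CC#Cc1cccs1 | intermediate
12 | [2,2'-bithiophen]-5-ylmethanol | OCc1ccc(-c2cccs2)s1 | intermediate
13 | 3-methylbut-2-enoic acid | CC(C)=CC(=O)O | starting material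
14 | [2,2'-bithiophen]-5-ylmethyl 3-methylbut-2-enoate | CC(C)=CC(=O)OCc1ccc(-c2cccs2)s1 | intermediate
15 | (5'-iodo-[2,2'-bithiophen]-5-yl)methyl 3-methylbut-2-enoate | CC(C)=CC(=O)OCc1ccc(-c2ccc(I)s2)s1 | intermediate
16 | but-3-yn-1-ol | C#CCCO | starting material
17 | 3-methylbutanoic anhydride | CC(C)CC(=O)OC(=O)CC(C)C | starting material
18 | but-3-yn-1-yl 3-methylbutanoate | C#CCCOC(=O)CC(C)C | intermediate
19 | {5'-[4-(3-methylbutanoyloxy)but-1-yn-1-yl]-[2,2'-bithiophen]-5-yl}methyl 3-methylbut-2-enoate | CC(C)=CC(=O)OCc1ccc(-c2ccc(C#CCCOC(=O)CC(C)C)s2)s1 | target

Total step count: 9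
Longest linear sequence: 8 steps (steps 1, 2, 3, 4, 5, 6, 7, 9); step 8 is a side branch.

Steps most likely to fail

1. Step 5. The desilylated tetrayne may polymerise faster than it takes up sulfide, or the first sulfide may enter at an internal carbon so that a ring closes across C4–C7 and two alkynes are left over. The fallback forms only ring A by annulation, on a diyne that already carries ring B. It sets out from 6. A one-pot fluoride desilylation and Sonogashira coupling (CsF, PdCl2(PPh3)2, CuI, Et3N, wet THF, rt) would release penta-2,4-diyn-1-ol F1 in the flask and couple it at once with commercial 2-iodothiophene to give 11, which is isolated this time. Na2S·9H2O in DMSO at 20–50 °C should then close ring A on this ordinary aryl alkyl diyne, and the route is rejoined at 12.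

2. Step 4. The trimethylsilyl cap may be lost in the aqueous amine, after which the freed terminus couples again, or either alkyne partner may homocouple. The fallback builds the C8 chain symmetrically and then differentiates its ends, with no bromoalkyne or amine involved. It sets out from 3. Oxidative Hay homocoupling (CuCl, TMEDA, O2, acetone, rt) would give 1,8-bis(trimethylsilyl)octa-1,3,5,7-tetrayne F2. One silyl group is then cleaved with MeLi·LiBr (1.0 equiv, THF, −78 → −20 °C) to give lithium 8-(trimethylsilyl)octa-1,3,5,7-tetrayn-1-ide F3, which is trapped with paraformaldehyde 4 and quenched with aq. NH4Cl. The route is rejoined at 8. The mono-desilylation is established for the diyne and is extended here to the tetrayne.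

3. Step 7. The iodination may lack positional control (attack at a β-carbon or double iodination), or the thienylmethyl C–O bond may ionise under the electrophilic conditions. The fallback places the iodine by deprotonation rather than electrophilic substitution, and before the ester exists. It sets out from 12. n-BuLi (2.2 equiv, THF, −78 → 0 °C) should deprotonate the hydroxyl and the acidic α-position C5' to give lithium (5'-lithio-[2,2'-bithiophen]-5-yl)methanolate F4. I2 at −78 °C followed by aq. NH4Cl would give (5'-iodo-[2,2'-bithiophen]-5-yl)methanol F5. Steglich esterification with 13 (DCC, DMAP, CH2Cl2, 0 °C) then rejoins the route at 15.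

Further compounds
F1 | step 5 | penta-2,4-diyn-1-ol | OCC#CC#C
F2 | step 4 | 1,8-bis(trimethylsilyl)octa-1,3,5,7-tetrayne | C[Si](C)(C)C#CC#CC#CC#C[Si](C)(C)C
F3 | step 4 | lithium 8-(trimethylsilyl)octa-1,3,5,7-tetrayn-1-ide | [Li]C#CC#CC#CC#C[Si](C)(C)C
F4 | step 7 | lithium (5'-lithio-[2,2'-bithiophen]-5-yl)methanolate | [Li]OCc1ccc(-c2ccc([Li])s2)s1
F5 | step 7 | (5'-iodo-[2,2'-bithiophen]-5-yl)methanol | OCc1ccc(-c2ccc(I)s2)s1
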